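**Assumption:** atoms carry the germacranolide locants of the target (C1–C10 ring, C11–C13 lactone arm, C12 the lactone carbonyl, C14 on C10, C15 on C4). Stereodescriptors in names refer to these locants.

## Retrosynthetic overview

1. Target ⇐ Mitsunobu acetoxylation with inversion at C6 ⇐ OH-directed epoxidation of the 4Z alkene ⇐ CBS reduction of a cyclodeca-1(10)E,4Z-dien-6-one.
2. Ten-membered ring ⇐ Grob-type ring expansion (C1–C6 cleavage) of a cis-fused decalin-6,10-diol 10-mesylate that already carries the cis-fused α-methylene lactone.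
3. Ring B and the lactone ⇐ intramolecular indium Barbier addition of a 3-(bromomethyl)butenolide to the ring A enone (C6–C7); butenolide ⇐ ring-closing metathesis.
4. Ring A ⇐ enantioselective Diels–Alder of a prenal-derived silyloxydiene with (Z)-β-acetoxyvinyl methyl ketone; C8 by boron aldol with acrolein, C10 by chelation-controlled MeMgBr addition.
5. Ring order: ring A → butenolide → ring B with lactone → ten-membered ring → oxirane.

## Route

**Step 1**
Reactants: 1 3-methylbut-2-enal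
Product: 2 (E)-triethyl[(3-methylbuta-1,3-dien-1-yl)oxy]silane
Conditions: Et3SiOTf, Et3N, Et2O, 0 °C to rt
Reagents that add atoms: triethylsilyl trifluoromethanesulfonate CC[Si](CC)(CC)OS(=O)(=O)C(F)(F)F
Why: γ-deprotonation and O-silylation of the enal (silyl dienol ether formation) gives the E enol ether; no stereocentre is formed.

**Step 2**
Reactants: 3 but-3-yn-2-one
Product: 4 (Z)-3-oxobut-1-en-1-yl acetate
Conditions: AcOH, Ru(η3-CH2C(CH3)CH2)2(dppb) (2 mol %), toluene, 45 °C
Reagents that add atoms: acetic acid CC(=O)O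
Why: anti-Markovnikov hydro-oxycarbonylation of a terminal alkyne places the acetate on the terminal carbon by anti addition, which gives the Z enol ester.

**Step 3**
Reactants: 2 (E)-triethyl[(3-methylbuta-1,3-dien-1-yl)oxy]silane, 4 (Z)-3-oxobut-1-en-1-yl acetate
Product: 5 (1S,2S,6R)-1-acetyl-4-methyl-6-(triethylsilyloxy)cyclohex-4-en-2-yl acetate (all-cis)
Conditions: o-tolyl-CBS-oxazaborolidinium triflimide (20 mol %, in the enantiomer chosen to give 5), CH2Cl2, −78 to −40 °C
Reagents that add atoms: none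
Why: Proposed new method: enantioselective Diels–Alder of a (Z)-β-acyloxy vinyl ketone under chiral oxazaborolidinium catalysis, in which boron binds the ketone and lowers the LUMO while the cis-acetoxy group points away from the catalyst so the Z geometry survives, the 1-silyloxy and 3-methyl groups of the diene both direct C6–C1/C3–C2 bonding, endo approach puts OSiEt3, acetyl and OAc all cis, and the catalyst aryl groups shield one face to give (1S,2S,6R); the closest known reaction type is the Corey oxazaborolidinium-catalysed Diels–Alder of enones and quinones with silyloxydienes, not yet shown for cis-β-oxygenated acyclic enones.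

**Step 4**
Reactants: 5 (1S,2S,6R)-1-acetyl-4-methyl-6-(triethylsilyloxy)cyclohex-4-en-2-yl acetate, 6 acrolein
Product: 7 (1S,2S,6R)-1-[(3R)-3-hydroxypent-4-enoyl]-4-methyl-6-(triethylsilyloxy)cyclohex-4-en-2-yl acetate
Conditions: (−)-Ipc2BCl, Et3N, Et2O, −78 °C; 6, −78 to −20 °C; H2O2, pH 7 buffer, MeOH
Reagents that add atoms: none
Why: Paterson boron aldol, in which Ipc2BCl/Et3N enolises only toward the methyl group (so no enolate at C1 and no β-elimination) and the isopinocampheyl ligands, in the enantiomer chosen for Re-face attack on the aldehyde, set 8R.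

**Step 5**
Reactants: 7 (1S,2S,6R)-1-[(3R)-3-hydroxypent-4-enoyl]-4-methyl-6-(triethylsilyloxy)cyclohex-4-en-2-yl acetate
Product: 8 (1S,2S,6R)-1-[(2S,4R)-2,4-dihydroxyhex-5-en-2-yl]-4-methyl-6-(triethylsilyloxy)cyclohex-4-en-2-yl acetate
Conditions: MeMgBr (3 equiv), CH2Cl2/Et2O, −78 °C
Reagents that add atoms: methylmagnesium bromide C[Mg]Br
Why: chelation-controlled Grignard addition, in which the magnesium β-alkoxide holds the C10 ketone in a six-membered chelate and methyl adds anti to the C8 vinyl group to give the 1,3-syn diol (10S), the ketone reacting faster than the acetate at −78 °C.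

**Step 6**
Reactants: 8 (1S,2S,6R)-1-[(2S,4R)-2,4-dihydroxyhex-5-en-2-yl]-4-methyl-6-(triethylsilyloxy)cyclohex-4-en-2-yl acetate, 9 2-(bromomethyl)acrylic acid
Product: 10 (3R,5S)-5-[(1S,2S,6R)-2-acetoxy-4-methyl-6-(triethylsilyloxy)cyclohex-4-en-1-yl]-5-hydroxyhex-1-en-3-yl 2-(bromomethyl)acrylate
Conditions: DIC, DMAP (5 mol %), CH2Cl2, −20 to 0 °C
Reagents that add atoms: none
Why: Steglich esterification acylates the secondary allylic C8 hydroxyl and leaves the tertiary C10 hydroxyl untouched; no stereocentre changes.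

**Step 7**
Reactants: 10 (3R,5S)-5-[(1S,2S,6R)-2-acetoxy-4-methyl-6-(triethylsilyloxy)cyclohex-4-en-1-yl]-5-hydroxyhex-1-en-3-yl 2-(bromomethyl)acrylate
Product: 11 (1S,2S,6R)-1-{(2S)-1-[(2R)-4-(bromomethyl)-5-oxo-2,5-dihydrofuran-2-yl]-2-hydroxypropan-2-yl}-4-methyl-6-(triethylsilyloxy)cyclohex-4-en-2-yl acetate
Conditions: second-generation Hoveyda–Grubbs catalyst RuCl2(SIMes)(=CH-C6H4-2-O-i-Pr) (5 mol %), toluene, 80 °C
Reagents that add atoms: none
Why: ring-closing metathesis between the vinyl group and the acrylate closes the butenolide (C7=C11), while the trisubstituted ring A alkene is inert and C8 is untouched.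

**Step 8**
Reactants: 11 (1S,2S,6R)-1-{(2S)-1-[(2R)-4-(bromomethyl)-5-oxo-2,5-dihydrofuran-2-yl]-2-hydroxypropan-2-yl}-4-methyl-6-(triethylsilyloxy)cyclohex-4-en-2-yl acetate
Product: 12 (1R,2S)-1-{(2S)-1-[(2R)-4-(bromomethyl)-5-oxo-2,5-dihydrofuran-2-yl]-2-hydroxypropan-2-yl}-4-methyl-6-oxocyclohex-4-en-2-yl acetate
Conditions: DDQ, CH2Cl2/pH 7 buffer, rt
Reagents that add atoms: none
Why: DDQ oxidation of an allylic silyl ether (hydride abstraction at C6, then loss of silanol) gives the enone under neutral conditions, which avoids E1cB loss of the C2 acetate.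

**Step 9**
Reactants: 12 (1R,2S)-1-{(2S)-1-[(2R)-4-(bromomethyl)-5-oxo-2,5-dihydrofuran-2-yl]-2-hydroxypropan-2-yl}-4-methyl-6-oxocyclohex-4-en-2-yl acetate
Product: 13 (1R,2S,6R,7R,8R,10S)-2-acetoxy-6,10-dihydroxy-1,6-cyclogermacra-4,11(13)-dien-8,12-olide (cadinane-type; rings A/B cis-fused, lactone cis-fused)
Conditions: In (powder), THF/H2O 4:1, rt
Reagents that add atoms: none
Why: intramolecular Barbier allylation, in which the allylindium from the bromomethylbutenolide adds 1,2 to the enone through its γ-carbon C7 to close six-membered ring B, the tether forcing attack syn to C9 (cis lactone, 7R) and axial attack on the face of the C1 side chain giving the cis ring fusion (6R).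

**Step 10**
Reactants: 13 (1R,2S,6R,7R,8R,10S)-2-acetoxy-6,10-dihydroxy-1,6-cyclogermacra-4,11(13)-dien-8,12-olide
Product: 15 (2S,7R,8R)-2-acetoxy-6-oxogermacra-1(10)E,4Z,11(13)-trien-8,12-olide, via tertiary mesylate 14 (not isolated)
Conditions: MsCl, Et3N, CH2Cl2, −40 °C; then KN(SiMe3)2, THF, −78 to −30 °C
Reagents that add atoms: methanesulfonyl chloride CS(=O)(=O)Cl
Why: Grob fragmentation (ring expansion 6/6 → 10), in which the less hindered C10 methyl carbinol is sulfonylated and the C6 alkoxide then cleaves C1–C6 anti-periplanar to the equatorial C10–OMs bond, with C2 equatorial on ring B and therefore anti to C9 (1(10)E), while the 4Z enone geometry is inherited from ring A.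

**Step 11**
Reactants: 15 (2S,7R,8R)-2-acetoxy-6-oxogermacra-1(10)E,4Z,11(13)-trien-8,12-olide
Product: 16 (2S,6S,7S,8R)-2-acetoxy-6-hydroxygermacra-1(10)E,4Z,11(13)-trien-8,12-olide
Conditions: (S)-Me-CBS (0.5 equiv), catecholborane, toluene, −78 °C
Reagents that add atoms: none
Why: Corey–Bakshi–Shibata 1,2-reduction, in which the alkenyl arm C5 acts as the large group so that (S)-Me-CBS delivers hydride to give the C6 alcohol epimeric to the target acetate, and catecholborane leaves the alkenes and esters alone.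

**Step 12**
Reactants: 16 (2S,6S,7S,8R)-2-acetoxy-6-hydroxygermacra-1(10)E,4Z,11(13)-trien-8,12-olide
Product: 17 (2S,4R,5S,6R,7S,8R)-2-acetoxy-4,5-epoxy-6-hydroxygermacra-1(10)E,11(13)-dien-8,12-olide
Conditions: VO(acac)2 (5 mol %), t-BuOOH, CH2Cl2, 0 °C
Reagents that add atoms: tert-butyl hydroperoxide CC(C)(C)OO
Why: hydroxyl-directed (Sharpless–Michaelson) epoxidation touches only the allylic-alcohol alkene and, through the A(1,3)-minimised conformer of the Z-allylic alcohol, delivers oxygen syn to the hydroxyl (threo), setting 4R,5S as a cis-oxirane.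

**Step 13**
Reactants: 17 (2S,4R,5S,6R,7S,8R)-2-acetoxy-4,5-epoxy-6-hydroxygermacra-1(10)E,11(13)-dien-8,12-olide
Product: 18 (2S,4R,5S,6S,7R,8R)-2,6-diacetoxy-4,5-epoxygermacra-1(10)E,11(13)-dien-8,12-olide (CNP0270851.1)
Conditions: AcOH, PPh3, DIAD, toluene, 0 °C to rt
Reagents that add atoms: acetic acid CC(=O)O
Why: Mitsunobu esterification displaces the activated C6 oxygen by acetate with SN2 inversion, giving the 6S acetate anti to the oxirane oxygen as in the target.

## Compound list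

1 | 3-methylbut-2-enal | CC(C)=CC=O | starting material
2 | (E)-triethyl[(3-methylbuta-1,3-dien-1-yl)oxy]silane | C=C(C)/C=C/O[Si](CC)(CC)CC | intermediate
3 | but-3-yn-2-one | CC(=O)C#C | starting material
4 | (Z)-3-oxobut-1-en-1-yl acetate | CC(=O)/C=C\OC(C)=O | intermediate
5 | (1S,2S,6R)-1-acetyl-4-methyl-6-(triethylsilyloxy)cyclohex-4-en-2-yl acetate | CC(=O)[C@H]1[C@@H](OC(C)=O)CC(C)=C[C@H]1O[Si](CC)(CC)CC | intermediate
6 | acrolein | C=CC=O | starting material
7 | (1S,2S,6R)-1-[(3R)-3-hydroxypent-4-enoyl]-4-methyl-6-(triethylsilyloxy)cyclohex-4-en-2-yl acetate | C=C[C@H](O)CC(=O)[C@H]1[C@@H](OC(C)=O)CC(C)=C[C@H]1O[Si](CC)(CC)CC | intermediate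
8 | (1S,2S,6R)-1-[(2S,4R)-2,4-dihydroxyhex-5-en-2-yl]-4-methyl-6-(triethylsilyloxy)cyclohex-4-en-2-yl acetate | C=C[C@H](O)C[C@](C)(O)[C@H]1[C@@H](OC(C)=O)CC(C)=C[C@H]1O[Si](CC)(CC)CC | intermediate
9 | 2-(bromomethyl)acrylic acid | C=C(CBr)C(=O)O | starting material
10 | (3R,5S)-5-[(1S,2S,6R)-2-acetoxy-4-methyl-6-(triethylsilyloxy)cyclohex-4-en-1-yl]-5-hydroxyhex-1-en-3-yl 2-(bromomethyl)acrylate | C=C[C@H](OC(=O)C(=C)CBr)C[C@](C)(O)[C@H]1[C@@H](OC(C)=O)CC(C)=C[C@H]1O[Si](CC)(CC)CC | intermediate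
11 | (1S,2S,6R)-1-{(2S)-1-[(2R)-4-(bromomethyl)-5-oxo-2,5-dihydrofuran-2-yl]-2-hydroxypropan-2-yl}-4-methyl-6-(triethylsilyloxy)cyclohex-4-en-2-yl acetate | O=C1O[C@H](C[C@](C)(O)[C@H]2[C@@H](OC(C)=O)CC(C)=C[C@H]2O[Si](CC)(CC)CC)C=C1CBr | intermediate
12 | (1R,2S)-1-{(2S)-1-[(2R)-4-(bromomethyl)-5-oxo-2,5-dihydrofuran-2-yl]-2-hydroxypropan-2-yl}-4-methyl-6-oxocyclohex-4-en-2-yl acetate | O=C1O[C@H](C[C@](C)(O)[C@H]2[C@@H](OC(C)=O)CC(C)=CC2=O)C=C1CBr | intermediate
13 | (1R,2S,6R,7R,8R,10S)-2-acetoxy-6,10-dihydroxy-1,6-cyclogermacra-4,11(13)-dien-8,12-olide | C=C1C(=O)O[C@@H]2C[C@](C)(O)[C@H]3[C@@H](OC(C)=O)CC(C)=C[C@@]3(O)[C@H]12 | intermediate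
14 | 10-O-methanesulfonate of 13 (tertiary mesylate) | C=C1C(=O)O[C@@H]2C[C@](C)(OS(C)(=O)=O)[C@H]3[C@@H](OC(C)=O)CC(C)=C[C@@]3(O)[C@H]12 | intermediate
15 | (2S,7R,8R)-2-acetoxy-6-oxogermacra-1(10)E,4Z,11(13)-trien-8,12-olide | C=C1C(=O)O[C@@H]2C/C(C)=C/[C@@H](OC(C)=O)C/C(C)=C\C(=O)[C@H]12 | intermediate
16 | (2S,6S,7S,8R)-2-acetoxy-6-hydroxygermacra-1(10)E,4Z,11(13)-trien-8,12-olide | C=C1C(=O)O[C@@H]2C/C(C)=C/[C@@H](OC(C)=O)C/C(C)=C\[C@H](O)[C@H]12 | intermediate
17 | (2S,4R,5S,6R,7S,8R)-2-acetoxy-4,5-epoxy-6-hydroxygermacra-1(10)E,11(13)-dien-8,12-olide | C=C1C(=O)O[C@@H]2C/C(C)=C/[C@@H](OC(C)=O)C[C@@]3(C)O[C@H]3[C@H](O)[C@H]12 | intermediate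
18 | (2S,4R,5S,6S,7R,8R)-2,6-diacetoxy-4,5-epoxygermacra-1(10)E,11(13)-dien-8,12-olide (CNP0270851.1) | C=C1C(=O)O[C@@H]2C/C(C)=C/[C@@H](OC(C)=O)C[C@@]3(C)O[C@H]3[C@@H](OC(C)=O)[C@H]12 | target

## Step count and risks

Total steps: 13. Longest linear sequence: 12 (steps 1 and 3–13; step 2 is a one-step side branch).

**Most likely to fail, 1: the new enantioselective cycloaddition (2 + 4 → 5).** The acid catalyst may isomerise 4 to the E enol ester. That would give the C1 epimer, which after the later fragmentation leads to the 1(10)Z ring, and the facial selectivity is untested. The fallback sets out from 2 and 4 and uses known chemistry: an uncatalysed thermal Diels–Alder reaction (toluene, 60 °C) gives 5 as the racemate, that is together with the mirror-image adduct (1R,2R,6S)-1-acetyl-4-methyl-6-(triethylsilyloxy)cyclohex-4-en-2-yl acetate F1. A lipase kinetic resolution (Candida antarctica lipase B, pH 7 buffer/acetone) then hydrolyses only F1 to the alcohol (1R,2R,6S)-2-acetyl-5-methyl-3-(triethylsilyloxy)cyclohex-4-en-1-ol F2. The unreacted acetate is separated by chromatography and the route is rejoined at compound 5.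

**Most likely to fail, 2: the mesylation/Grob ring expansion (13 → 15).** The tertiary mesylate 14 may eliminate, C6–OH may be sulfonylated instead, or the cis-fused decalin may fragment from the other chair and give some 1(10)Z product. The fallback sets out from 12 and separates the two oxygens by protection. A CrCl2-catalysed Nozaki–Hiyama–Kishi cyclisation with Mn and Me3SiCl closes ring B and delivers the carbinol directly as its silyl ether, the 6-O-trimethylsilyl ether of 13 F3. Mesylation of the only free hydroxyl gives the 6-O-trimethylsilyl-10-O-mesyl derivative F4. Bu4NF at −78 °C then unmasks the alkoxide, which fragments at once, and the route is rejoined at compound 15.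

**Most likely to fail, 3: the Mitsunobu inversion next to the oxirane (17 → 18).** The secondary carbinol is hindered, and the oxirane oxygen or the 1(10) alkene may take part. The fallback sets out from 17 and replaces the SN2 step by oxidation and reduction. Dess–Martin periodinane gives the epoxy ketone (2S,4R,5R,7R,8R)-2-acetoxy-4,5-epoxy-6-oxogermacra-1(10)E,11(13)-dien-8,12-olide F5. Zn(BH4)2 in Et2O at −20 °C reduces α,β-epoxy ketones anti-selectively through a zinc chelate and gives the 6-epimeric alcohol (2S,4R,5S,6S,7S,8R)-2-acetoxy-4,5-epoxy-6-hydroxygermacra-1(10)E,11(13)-dien-8,12-olide F6. Ac2O, pyridine and DMAP then give compound 18.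

## Further compounds

F1 | step 3 | (1R,2R,6S)-1-acetyl-4-methyl-6-(triethylsilyloxy)cyclohex-4-en-2-yl acetate (enantiomer of 5) | CC(=O)[C@@H]1[C@H](OC(C)=O)CC(C)=C[C@@H]1O[Si](CC)(CC)CC
F2 | step 3 | (1R,2R,6S)-2-acetyl-5-methyl-3-(triethylsilyloxy)cyclohex-4-en-1-ol (descriptors on target locants) | CC(=O)[C@@H]1[C@H](O)CC(C)=C[C@@H]1O[Si](CC)(CC)CC
F3 | step 10 | 6-O-trimethylsilyl ether of 13 | C=C1C(=O)O[C@@H]2C[C@](C)(O)[C@H]3[C@@H](OC(C)=O)CC(C)=C[C@@]3(O[Si](C)(C)C)[C@H]12
F4 | step 10 | 6-O-trimethylsilyl-10-O-methanesulfonyl derivative of 13 | C=C1C(=O)O[C@@H]2C[C@](C)(OS(C)(=O)=O)[C@H]3[C@@H](OC(C)=O)CC(C)=C[C@@]3(O[Si](C)(C)C)[C@H]12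
F5 | step 13 | (2S,4R,5R,7R,8R)-2-acetoxy-4,5-epoxy-6-oxogermacra-1(10)E,11(13)-dien-8,12-olide | C=C1C(=O)O[C@@H]2C/C(C)=C/[C@@H](OC(C)=O)C[C@@]3(C)O[C@H]3C(=O)[C@H]12
F6 | step 13 | (2S,4R,5S,6S,7S,8R)-2-acetoxy-4,5-epoxy-6-hydroxygermacra-1(10)E,11(13)-dien-8,12-olide | C=C1C(=O)O[C@@H]2C/C(C)=C/[C@@H](OC(C)=O)C[C@@]3(C)O[C@H]3[C@@H](O)[C@H]12
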